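The target is cut at the propyl linker into (S)-3-methylazecane and a 1-(3-chloropropyl)-3,4-bis(7,8-dimethoxyquinolin-5-yl)pyrrole. Everything rests on closing the ten-membered azecane ring at the N1–C10 bond, the unbranched N–CH2 bond remote from the C3 methyl stereocentre. N1 is tertiary in the target, so before closure it can carry a 2-nitrobenzenesulfonyl group, which makes N–H acidic enough for an intramolecular Mitsunobu alkylation by the primary C10 alcohol. One operation turns the open-chain (S)-N-(9-hydroxy-2-methylnonyl)sulfonamide, built from (R)-3-bromo-2-methylpropan-1-ol, into the medium ring; thiolate then removes the sulfonyl group and the amine is alkylated with the pyrrole fragment, before the four methyl ethers are cleaved.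

Key step: step 3

Remark: the target is taken as the free base; azecane positions are numbered N1, C2 (the CH2 between nitrogen and the stereocentre), C3 (methyl-bearing, S) and C4 to C10 (C10 being the second CH2 on nitrogen).

**Route**

Step 1
Reactants: 1 (R)-3-bromo-2-methylpropan-1-ol; 2 (6-bromohexyloxy)(tert-butyl)dimethylsilane
Product: 4 (S)-9-[(tert-butyldimethylsilyl)oxy]-2-methylnonan-1-ol, via Grignard reagent 3 (not isolated)
Conditions: 2, Mg, THF, 40 °C (2.5 equiv of 3); then 1, Li2CuCl4 (5 mol %), THF, −78 °C → rt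
Reagents that add atoms: none
Why: Kochi-type copper-catalysed sp3–sp3 cross-coupling of a primary alkyl Grignard reagent with a primary bromide, in which the first equivalent of 3 only deprotonates the hydroxyl group and the stereocentre, β to the reacting carbon, is carried through untouched (the descriptor changes from R to S only because the CIP priorities of the two arms swap).

Step 2
Reactants: 4 (S)-9-[(tert-butyldimethylsilyl)oxy]-2-methylnonan-1-ol
Product: 6 (S)-N-(9-hydroxy-2-methylnonyl)-2-nitrobenzenesulfonamide, via N-Boc-N-Ns silyl ether 5 (not isolated)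
Conditions: NsNHBoc, PPh3, DIAD, THF, 0 °C → rt; then HCl (4 M in dioxane), MeOH, rt
Reagents that add atoms: N-(tert-butoxycarbonyl)-2-nitrobenzenesulfonamide, CC(C)(C)OC(=O)NS(=O)(=O)c1ccccc1[N+](=O)[O-]
Why: Mitsunobu alkylation of the strongly acidic N-Boc sulfonamide (Fukuyama amine synthesis) should give clean mono-alkylation at the primary alcohol, and methanolic HCl then removes both the Boc group and the primary silyl ether while the sulfonamide stays intact.

Step 3
Reactants: 6 (S)-N-(9-hydroxy-2-methylnonyl)-2-nitrobenzenesulfonamide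
Product: 7 (S)-3-methyl-1-[(2-nitrophenyl)sulfonyl]azecane
Conditions: PPh3, DIAD, toluene–THF, slow addition of 6 (final concentration about 0.01 M), rt
Reagents that add atoms: none
Why: The betaine from PPh3 and DIAD deprotonates the sulfonamide N–H and converts the primary C10 hydroxyl into an alkoxyphosphonium ion, which the sulfonamide nitrogen N1 displaces in an intramolecular SN2 reaction that forms the N1–C10 bond with loss of Ph3PO. The closest known reaction type is the Fukuyama–Mitsunobu cyclisation of N-(ω-hydroxyalkyl)-2-nitrobenzenesulfonamides, an established entry to eight- to ten-membered cyclic amines. The azecane ring closes in a 10-exo-tet mode. No stereocentre is formed, and C3, which takes no part in the substitution and has no acidic hydrogen, should keep its (S) configuration. The step needs ring closure to win over intermolecular alkylation (cyclic dimer, oligomers) and N-alkylation to win over O-alkylation of the sulfonamide: slow addition at high dilution keeps the stationary concentration of 6 low, the electrophilic carbon is an unbranched primary centre far from the C3 branch, and the sulfonamide nitrogen is the only acidic nucleophile present.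

Step 4
Reactants: 7 (S)-3-methyl-1-[(2-nitrophenyl)sulfonyl]azecane
Product: 8 (S)-3-methylazecane
Conditions: PhSH, K2CO3, DMF, rt; acid–base extraction
Reagents that add atoms: none
Why: Fukuyama deprotection, in which thiophenolate adds to the nitroarene at the sulfonyl-bearing carbon (SNAr through a Meisenheimer complex) and the sulfonamide collapses to SO2 and the free secondary amine, with no other reactive group in the molecule.

Step 5
Reactants: 9 2,3-dimethoxyaniline
Product: 10 7,8-dimethoxyquinoline
Conditions: glycerol, sodium 3-nitrobenzenesulfonate, 70% H2SO4, 135 °C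
Reagents that add atoms: glycerol, OCC(O)CO
Why: Skraup quinoline synthesis (conjugate addition of the aniline to acrolein formed from glycerol, cyclisation, oxidation), in which ring closure can occur only at the single free ortho position of the aniline, so the 7,8-dimethoxy pattern is unambiguous.

Step 6
Reactants: 10 7,8-dimethoxyquinoline
Product: 11 5-bromo-7,8-dimethoxyquinoline
Conditions: NBS, MeCN, 0 °C → rt
Reagents that add atoms: N-bromosuccinimide, O=C1CCC(=O)N1Br
Why: Electrophilic aromatic bromination should go to C5, the peri position para to the 8-methoxy group, because C6 is only weakly activated by the 7-methoxy group (as at C3 of a 2-naphthyl ether) and the pyridine ring is deactivated.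

Step 7
Reactants: 11 5-bromo-7,8-dimethoxyquinoline
Product: 12 7,8-dimethoxy-5-(4,4,5,5-tetramethyl-1,3,2-dioxaborolan-2-yl)quinoline
Conditions: B2pin2, Pd(dppf)Cl2 (5 mol %), KOAc, 1,4-dioxane, 90 °C
Reagents that add atoms: bis(pinacolato)diboron, CC1(C)OB(OC1(C)C)B1OC(C)(C)C(C)(C)O1
Why: Miyaura borylation of an aryl bromide, which tolerates the methoxy groups and the quinoline nitrogen.

Step 8
Reactants: 13 1-(triisopropylsilyl)pyrrole
Product: 14 3,4-dibromo-1-(triisopropylsilyl)pyrrole
Conditions: NBS (2.0 equiv), THF, −78 °C → rt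
Reagents that add atoms: N-bromosuccinimide, O=C1CCC(=O)N1Br
Why: Electrophilic bromination of the pyrrole, in which the bulky silyl group on nitrogen shields C2 and C5 so that both bromine atoms should enter the β positions.

Step 9
Reactants: 14 3,4-dibromo-1-(triisopropylsilyl)pyrrole; 12 7,8-dimethoxy-5-(4,4,5,5-tetramethyl-1,3,2-dioxaborolan-2-yl)quinoline
Product: 15 5-[4-bromo-1-(triisopropylsilyl)-1H-pyrrol-3-yl]-7,8-dimethoxyquinoline
Conditions: Pd(PPh3)4 (5 mol %), Na2CO3, DME–H2O, 80 °C; 14 in excess (2.5 equiv), surplus recovered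
Reagents that add atoms: none
Why: Suzuki–Miyaura coupling that should stop at mono-arylation, because the dibromide is in excess, the triphenylphosphine catalyst leaves the product before a second oxidative addition, and the new peri-hindered quinolinyl group shields the remaining bromide.

Step 10
Reactants: 15 5-[4-bromo-1-(triisopropylsilyl)-1H-pyrrol-3-yl]-7,8-dimethoxyquinoline; 12 7,8-dimethoxy-5-(4,4,5,5-tetramethyl-1,3,2-dioxaborolan-2-yl)quinoline
Product: 17 5,5'-(1H-pyrrole-3,4-diyl)bis(7,8-dimethoxyquinoline), via N-TIPS bis(quinolinyl)pyrrole 16 (not isolated)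
Conditions: Pd(OAc)2 (5 mol %), SPhos, K3PO4, toluene–H2O, 100 °C; then TBAF, THF, rt
Reagents that add atoms: none
Why: Suzuki–Miyaura coupling of the hindered bromide with a biarylphosphine ligand suited to ortho- and peri-hindered partners, followed by fluoride cleavage of the N–Si bond, which also converges any material that lost the silyl group under the basic coupling conditions.

Step 11
Reactants: 17 5,5'-(1H-pyrrole-3,4-diyl)bis(7,8-dimethoxyquinoline)
Product: 18 5,5'-[1-(3-chloropropyl)-1H-pyrrole-3,4-diyl]bis(7,8-dimethoxyquinoline)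
Conditions: NaH, DMF, 0 °C; then Br(CH2)3Cl (3 equiv), 0 °C → rt
Reagents that add atoms: 1-bromo-3-chloropropane, ClCCCBr
Why: SN2 N-alkylation of the sodium pyrrolide should occur at the bromide end of the dihalide (better leaving group), and the excess of dihalide suppresses a second alkylation at the chloride end.

Step 12
Reactants: 18 5,5'-[1-(3-chloropropyl)-1H-pyrrole-3,4-diyl]bis(7,8-dimethoxyquinoline); 8 (S)-3-methylazecane
Product: 19 5,5'-{1-[3-((S)-3-methylazecan-1-yl)propyl]-1H-pyrrole-3,4-diyl}bis(7,8-dimethoxyquinoline)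
Conditions: K2CO3, NaI (cat.), MeCN, 80 °C
Reagents that add atoms: none
Why: SN2 N-alkylation of the secondary amine under Finkelstein catalysis, in which the dialkylamine is far more nucleophilic than the quinoline nitrogens and the C3 stereocentre is not involved.

Step 13
Reactants: 19 5,5'-{1-[3-((S)-3-methylazecan-1-yl)propyl]-1H-pyrrole-3,4-diyl}bis(7,8-dimethoxyquinoline)
Product: 20 5,5'-{1-[3-((S)-3-methylazecan-1-yl)propyl]-1H-pyrrole-3,4-diyl}bis(quinoline-7,8-diol)
Conditions: BBr3 (12 equiv), CH2Cl2, −78 °C → rt; then H2O; neutral work-up under argon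
Reagents that add atoms: none
Why: Lewis acid cleavage of the four aryl methyl ethers by BBr3, used in excess because the amine and the two quinoline nitrogens bind the reagent, with work-up under argon because the catechols are air-sensitive.

**Compound list**

1 | (R)-3-bromo-2-methylpropan-1-ol | C[C@H](CO)CBr | starting material
2 | (6-bromohexyloxy)(tert-butyl)dimethylsilane | CC(C)(C)[Si](C)(C)OCCCCCCBr | starting material
3 | {6-[(tert-butyldimethylsilyl)oxy]hexyl}magnesium bromide | CC(C)(C)[Si](C)(C)OCCCCCC[Mg]Br | intermediate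
4 | (S)-9-[(tert-butyldimethylsilyl)oxy]-2-methylnonan-1-ol | C[C@H](CO)CCCCCCCO[Si](C)(C)C(C)(C)C | intermediate
5 | tert-butyl (S)-{9-[(tert-butyldimethylsilyl)oxy]-2-methylnonyl}[(2-nitrophenyl)sulfonyl]carbamate | C[C@H](CN(C(=O)OC(C)(C)C)S(=O)(=O)c1ccccc1[N+](=O)[O-])CCCCCCCO[Si](C)(C)C(C)(C)C | intermediate
6 | (S)-N-(9-hydroxy-2-methylnonyl)-2-nitrobenzenesulfonamide | C[C@H](CNS(=O)(=O)c1ccccc1[N+](=O)[O-])CCCCCCCO | intermediate
7 | (S)-3-methyl-1-[(2-nitrophenyl)sulfonyl]azecane | C[C@H]1CCCCCCCN(S(=O)(=O)c2ccccc2[N+](=O)[O-])C1 | intermediate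
8 | (S)-3-methylazecane | C[C@H]1CCCCCCCNC1 | intermediate
9 | 2,3-dimethoxyaniline | COc1cccc(N)c1OC | starting material
10 | 7,8-dimethoxyquinoline | COc1ccc2cccnc2c1OC | intermediate
11 | 5-bromo-7,8-dimethoxyquinoline | COc1cc(Br)c2cccnc2c1OC | intermediate
12 | 7,8-dimethoxy-5-(4,4,5,5-tetramethyl-1,3,2-dioxaborolan-2-yl)quinoline | COc1cc(B2OC(C)(C)C(C)(C)O2)c2cccnc2c1OC | intermediate
13 | 1-(triisopropylsilyl)pyrrole | CC(C)[Si](C(C)C)(C(C)C)n1cccc1 | starting material
14 | 3,4-dibromo-1-(triisopropylsilyl)pyrrole | CC(C)[Si](C(C)C)(C(C)C)n1cc(Br)c(Br)c1 | intermediate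
15 | 5-[4-bromo-1-(triisopropylsilyl)-1H-pyrrol-3-yl]-7,8-dimethoxyquinoline | COc1cc(-c2cn([Si](C(C)C)(C(C)C)C(C)C)cc2Br)c2cccnc2c1OC | intermediate
16 | 5,5'-[1-(triisopropylsilyl)-1H-pyrrole-3,4-diyl]bis(7,8-dimethoxyquinoline) | COc1cc(-c2cn([Si](C(C)C)(C(C)C)C(C)C)cc2-c2cc(OC)c(OC)c3ncccc23)c2cccnc2c1OC | intermediate
17 | 5,5'-(1H-pyrrole-3,4-diyl)bis(7,8-dimethoxyquinoline) | COc1cc(-c2c[nH]cc2-c2cc(OC)c(OC)c3ncccc23)c2cccnc2c1OC | intermediate
18 | 5,5'-[1-(3-chloropropyl)-1H-pyrrole-3,4-diyl]bis(7,8-dimethoxyquinoline) | COc1cc(-c2cn(CCCCl)cc2-c2cc(OC)c(OC)c3ncccc23)c2cccnc2c1OC | intermediate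
19 | 5,5'-{1-[3-((S)-3-methylazecan-1-yl)propyl]-1H-pyrrole-3,4-diyl}bis(7,8-dimethoxyquinoline) | C[C@H]1CCCCCCCN(CCCn2cc(-c3cc(OC)c(OC)c4ncccc34)c(-c3cc(OC)c(OC)c4ncccc34)c2)C1 | intermediate
20 | 5,5'-{1-[3-((S)-3-methylazecan-1-yl)propyl]-1H-pyrrole-3,4-diyl}bis(quinoline-7,8-diol) | C[C@H]1CCCCCCCN(CCCn2cc(-c3cc(O)c(O)c4ncccc34)c(-c3cc(O)c(O)c4ncccc34)c2)C1 | target

**Step count and risks**

Total step count: 13. Longest linear sequence: 8 steps (steps 5, 6, 7, 9, 10, 11, 12, 13); the azecane arm contributes 6 (steps 1–4, 12, 13).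

Steps most likely to fail:

Step 3 (ring closure). Intermolecular alkylation may outrun closure of the strained medium ring, giving the twenty-membered cyclic dimer and oligomers, or the reduced azodicarboxylate may be alkylated instead. The fallback closes the ring at C7–C8 by olefin metathesis instead of at nitrogen. It sets out from 1: copper-catalysed coupling with but-3-enylmagnesium bromide (Li2CuCl4, THF) would give (S)-2-methylhept-6-en-1-ol F1. Mitsunobu reaction with an excess of 2-nitrobenzenesulfonamide (PPh3, DIAD) would give (S)-N-(2-methylhept-6-enyl)-2-nitrobenzenesulfonamide F2. N-alkylation with 4-bromobut-1-ene (K2CO3, DMF) would give (S)-N-(but-3-enyl)-N-(2-methylhept-6-enyl)-2-nitrobenzenesulfonamide F3. Ring-closing metathesis with the second-generation Grubbs catalyst RuCl2(=CHPh)(PCy3)(SIMes) in dilute CH2Cl2 would give (S)-3-methyl-1-[(2-nitrophenyl)sulfonyl]-1,2,3,4,5,6,9,10-octahydroazecine F4 as an alkene isomer mixture. Diimide reduction (TsNHNH2, NaOAc, aqueous THF, reflux), which spares the nitro group, would bring the route back to 7.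

Step 10 (second coupling). Oxidative addition into the bromide next to the peri-hindered quinolinyl group may be too slow, so that boronate 12 is lost by protodeboronation and the bromide is merely reduced. The fallback reverses the polarity of this coupling, putting boron on the electron-rich pyrrole and using the more readily activated quinolinyl bromide. It sets out from 15 and 11: Miyaura borylation of 15 (B2pin2, Pd(dppf)Cl2, KOAc, dioxane, 90 °C) would give 7,8-dimethoxy-5-[4-(4,4,5,5-tetramethyl-1,3,2-dioxaborolan-2-yl)-1-(triisopropylsilyl)-1H-pyrrol-3-yl]quinoline F5, which would be coupled with bromide 11 (Pd(OAc)2, SPhos, K3PO4, toluene–H2O). This comes back to the route at 16, which is desilylated with TBAF to 17 as in step 10.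

Step 13 (global demethylation). The electron-rich pyrrole with free 2- and 5-positions may decompose under BBr3 and HBr, cleavage may stay incomplete because boron is held by the basic nitrogens, and the bis-catechol may oxidise during isolation. The fallback moves ether cleavage to the robust bromoquinoline and unmasks the catechols at the end by hydrogenolysis. It sets out from 11: BBr3 in CH2Cl2 would give 5-bromoquinoline-7,8-diol F6, and benzylation (BnBr, K2CO3, DMF) would give 7,8-bis(benzyloxy)-5-bromoquinoline F7. Borylation as in step 7 would give 7,8-bis(benzyloxy)-5-(4,4,5,5-tetramethyl-1,3,2-dioxaborolan-2-yl)quinoline F8. Coupling of F8 with an excess of 14 as in step 9 would give 7,8-bis(benzyloxy)-5-[4-bromo-1-(triisopropylsilyl)-1H-pyrrol-3-yl]quinoline F9. A second coupling with F8 as in step 10 would give 5,5'-[1-(triisopropylsilyl)-1H-pyrrole-3,4-diyl]bis[7,8-bis(benzyloxy)quinoline] F10, and TBAF would give 5,5'-(1H-pyrrole-3,4-diyl)bis[7,8-bis(benzyloxy)quinoline] F11. Alkylation as in step 11 would give 5,5'-[1-(3-chloropropyl)-1H-pyrrole-3,4-diyl]bis[7,8-bis(benzyloxy)quinoline] F12, and reaction with 8 as in step 12 would give 5,5'-{1-[3-((S)-3-methylazecan-1-yl)propyl]-1H-pyrrole-3,4-diyl}bis[7,8-bis(benzyloxy)quinoline] F13. Hydrogenolysis (H2, Pd(OH)2 on carbon, MeOH–EtOAc, rt) would come back to the route at 20.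

**Further compounds**

F1 | step 3 | (S)-2-methylhept-6-en-1-ol | C[C@H](CO)CCCC=C
F2 | step 3 | (S)-N-(2-methylhept-6-enyl)-2-nitrobenzenesulfonamide | C[C@H](CNS(=O)(=O)c1ccccc1[N+](=O)[O-])CCCC=C
F3 | step 3 | (S)-N-(but-3-enyl)-N-(2-methylhept-6-enyl)-2-nitrobenzenesulfonamide | C[C@H](CN(CCC=C)S(=O)(=O)c1ccccc1[N+](=O)[O-])CCCC=C
F4 | step 3 | (S)-3-methyl-1-[(2-nitrophenyl)sulfonyl]-1,2,3,4,5,6,9,10-octahydroazecine | C[C@H]1CCCC=CCCN(S(=O)(=O)c2ccccc2[N+](=O)[O-])C1
F5 | step 10 | 7,8-dimethoxy-5-[4-(4,4,5,5-tetramethyl-1,3,2-dioxaborolan-2-yl)-1-(triisopropylsilyl)-1H-pyrrol-3-yl]quinoline | COc1cc(-c2cn([Si](C(C)C)(C(C)C)C(C)C)cc2B2OC(C)(C)C(C)(C)O2)c2cccnc2c1OC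
F6 | step 13 | 5-bromoquinoline-7,8-diol | Oc1cc(Br)c2cccnc2c1O
F7 | step 13 | 7,8-bis(benzyloxy)-5-bromoquinoline | Brc1cc(OCc2ccccc2)c(OCc2ccccc2)c2ncccc12
F8 | step 13 | 7,8-bis(benzyloxy)-5-(4,4,5,5-tetramethyl-1,3,2-dioxaborolan-2-yl)quinoline | CC1(C)OB(OC1(C)C)c1cc(OCc2ccccc2)c(OCc2ccccc2)c2ncccc12
F9 | step 13 | 7,8-bis(benzyloxy)-5-[4-bromo-1-(triisopropylsilyl)-1H-pyrrol-3-yl]quinoline | Brc1cn([Si](C(C)C)(C(C)C)C(C)C)cc1-c1cc(OCc2ccccc2)c(OCc2ccccc2)c2ncccc12
F10 | step 13 | 5,5'-[1-(triisopropylsilyl)-1H-pyrrole-3,4-diyl]bis[7,8-bis(benzyloxy)quinoline] | CC(C)[Si](C(C)C)(C(C)C)n1cc(-c2cc(OCc3ccccc3)c(OCc3ccccc3)c3ncccc23)c(-c2cc(OCc3ccccc3)c(OCc3ccccc3)c3ncccc23)c1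
F11 | step 13 | 5,5'-(1H-pyrrole-3,4-diyl)bis[7,8-bis(benzyloxy)quinoline] | c1[nH]cc(-c2cc(OCc3ccccc3)c(OCc3ccccc3)c3ncccc23)c1-c1cc(OCc2ccccc2)c(OCc2ccccc2)c2ncccc12
F12 | step 13 | 5,5'-[1-(3-chloropropyl)-1H-pyrrole-3,4-diyl]bis[7,8-bis(benzyloxy)quinoline] | ClCCCn1cc(-c2cc(OCc3ccccc3)c(OCc3ccccc3)c3ncccc23)c(-c2cc(OCc3ccccc3)c(OCc3ccccc3)c3ncccc23)c1
F13 | step 13 | 5,5'-{1-[3-((S)-3-methylazecan-1-yl)propyl]-1H-pyrrole-3,4-diyl}bis[7,8-bis(benzyloxy)quinoline] | C[C@H]1CCCCCCCN(CCCn2cc(-c3cc(OCc4ccccc4)c(OCc4ccccc4)c4ncccc34)c(-c3cc(OCc4ccccc4)c(OCc4ccccc4)c4ncccc34)c2)C1
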